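**Retrosynthetic overview**
1. The C(sp)–C(sp2) bond of the enyne is cut last: Sonogashira coupling of dioxane alkyne 16 with (E)-1-iodoundeca-1,10-diene 19 (from dec-9-en-1-ol by oxidation and Takai olefination).
2. The strategy rests on C3 of the 1,2-dioxane ring (O1–O2–C3–C4–C5–C6): it carries the ring oxygen O2 and the CH2CO2Me arm (C2, C1), the pattern left by oxypalladation of a terminal alkene followed by methoxycarbonylation.
3. The only ring is therefore closed by cutting O2–C3, C2–C1 and the ester C–O bond back to hydroperoxyketal 11, CO and methanol; a chiral palladium catalyst sets C3 (S).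
4. C6 (R) is settled after ring closure by acid equilibration to the anomer with axial methoxy.
5. Hydroperoxyketal 11 comes from ketone 8 (Weinreb amide of silylated hex-5-ynoic acid plus but-3-enylmagnesium bromide) by ketalisation and exchange with H2O2.

Key step: step 6

Assumption: the sense of induction of a bisoxazoline–palladium catalyst with a hydroperoxide nucleophile cannot be predicted with confidence. The (S,S)-ligand is written; its antipode is to be used if a first trial shows that it is the one giving 3S.

**Step 1**
Reactants: 1 hex-5-ynoic acid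
Product: 3 6-(triisopropylsilyl)hex-5-ynoic acid, via dilithium hex-5-ynoate acetylide 2 (not isolated)
Conditions: n-BuLi (2.1 equiv), THF, −78 °C; TIPSCl (1.1 equiv), −78 °C → rt; 1 M HCl work-up
Reagents that add atoms: chlorotriisopropylsilane, CC(C)[Si](Cl)(C(C)C)C(C)C
Why: Double deprotonation gives the carboxylate–acetylide dianion, which is silylated at its more basic acetylide carbon (C-silylation of a lithium acetylide), while the lithium carboxylate is inert to the hindered chlorosilane and any silyl ester is cleaved in the acidic work-up.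

**Step 2**
Reactants: 3 6-(triisopropylsilyl)hex-5-ynoic acid
Product: 5 N-methoxy-N-methyl-6-(triisopropylsilyl)hex-5-ynamide, via acyl imidazole 4 (not isolated)
Conditions: 1,1'-carbonyldiimidazole, CH2Cl2, rt; then MeNH(OMe)·HCl, rt
Reagents that add atoms: N,O-dimethylhydroxylamine hydrochloride, CNOC.Cl; 1,1'-carbonyldiimidazole, O=C(n1ccnc1)n1ccnc1 (supplies the imidazole of intermediate 4 only)
Why: Carbonyldiimidazole activation followed by aminolysis of the acyl imidazole (Weinreb amide formation) runs under near-neutral conditions that leave the silylalkyne untouched.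

**Step 3**
Reactants: 5 N-methoxy-N-methyl-6-(triisopropylsilyl)hex-5-ynamide; 6 but-3-enylmagnesium bromide (purchased as a THF solution)
Product: 8 10-(triisopropylsilyl)dec-1-en-9-yn-5-one, via magnesium hemiaminal chelate 7 (not isolated)
Conditions: THF, 0 °C; sat. aq. NH4Cl
Reagents that add atoms: none
Why: Weinreb ketone synthesis, in which the five-membered magnesium chelate 7 holds the tetrahedral adduct until work-up, so that only one butenyl group is added.

**Step 4**
Reactants: 8 10-(triisopropylsilyl)dec-1-en-9-yn-5-one
Product: 9 (6,6-dimethoxydec-9-en-1-yn-1-yl)triisopropylsilane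
Conditions: HC(OMe)3 (as solvent), p-TsOH·H2O (cat.), rt; Et3N quench, base-washed silica
Reagents that add atoms: trimethyl orthoformate, COC(OC)OC
Why: Acid-catalysed ketalisation with the orthoester as methoxy source and water scavenger should go to completion, and the silylalkyne and terminal alkene are inert to catalytic sulfonic acid.

**Step 5**
Reactants: 9 (6,6-dimethoxydec-9-en-1-yn-1-yl)triisopropylsilane; 10 hydrogen peroxide
Product: 11 (6-hydroperoxy-6-methoxydec-9-en-1-yn-1-yl)triisopropylsilane (racemic)
Conditions: anhydrous H2O2 in Et2O (ca. 5 equiv), camphorsulfonic acid (5 mol %), 0 °C, stopped before full conversion; NaHCO3 quench, unreacted 9 recycled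
Reagents that add atoms: hydrogen peroxide (10), OO
Why: Acid-catalysed peroxyketal exchange, in which the methoxycarbenium ion from 9 is captured by H2O2 (an α-effect nucleophile) and the second exchange is slower because it must pass through a less stabilised peroxycarbenium ion; the new C6 centre is racemic, which is accepted.

**Step 6**
Reactants: 11 (6-hydroperoxy-6-methoxydec-9-en-1-yn-1-yl)triisopropylsilane (racemic); 12 carbon monoxide; 13 methanol
Product: 14 methyl 2-[(3S)-6-methoxy-6-[5-(triisopropylsilyl)pent-4-yn-1-yl]-1,2-dioxan-3-yl]acetate (mixture of C6 epimers)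
Conditions: Pd(OCOCF3)2 (10 mol %), (S,S)-Bn-BOXAX [2,2'-bis((4S)-4-benzyl-4,5-dihydrooxazol-2-yl)-1,1'-binaphthyl] (20 mol %), p-benzoquinone (2 equiv), CO (1 atm), MeOH (10 equiv), CH2Cl2, 0 °C → rt
Reagents that add atoms: carbon monoxide (12), [C-]#[O+]; methanol (13), CO
Why: Proposed new method: ligand-bound divalent palladium binds the terminal alkene, the distal hydroperoxy oxygen adds to the internal alkene carbon, the primary alkylpalladium at C2 inserts CO, and methanolysis of the acylpalladium releases the methyl ester and zerovalent palladium, which benzoquinone returns to the divalent state. The closest known reactions are the divalent-palladium cyclisation of unsaturated tertiary hydroperoxides to 1,2-dioxanes (which ends in β-hydride elimination) and the enantioselective alkoxycarbonylative Wacker cyclisation of alkenols and alkenylphenols with Pd(OCOCF3)2, a bisoxazoline, benzoquinone, CO and methanol. The 1,2-dioxane closes 6-exo-trig, because the two-carbon tether between C6 and the alkene makes 7-endo attack at the terminal carbon unfavourable. C3 is set by the chiral ligand, which selects the alkene face offered to the peroxy oxygen, while C6 is left as a mixture. The step needs CO insertion to outrun β-hydride elimination (secured by the CO atmosphere and a primary alkylpalladium), survival of the hydroperoxyketal (it is tertiary with no α-hydrogen, methanol is held to a few equivalents against reversion to the ketal, and copper salts are left out to avoid one-electron O–O cleavage), and an inert alkyne (the triisopropylsilyl cap blocks alkyne carbonylation). It also needs the ligand to decide the alkene face for both enantiomers of 11, which is plausible because C6 lies 1,4 to the forming centre and differs only in OMe against CH2, and any methanol exchange at C6 under the Lewis-acidic conditions would only help by interconverting the two.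

**Step 7**
Reactants: 14 methyl 2-[(3S)-6-methoxy-6-[5-(triisopropylsilyl)pent-4-yn-1-yl]-1,2-dioxan-3-yl]acetate (C6 epimers); 13 methanol
Product: 15 methyl 2-[(3S,6R)-6-methoxy-6-[5-(triisopropylsilyl)pent-4-yn-1-yl]-1,2-dioxan-3-yl]acetate
Conditions: camphorsulfonic acid (10 mol %), MeOH (5 equiv), CH2Cl2, rt
Reagents that add atoms: methanol (13), CO (exchanges with the C6 methoxy group)
Why: Acid-catalysed anomerisation of the cyclic peroxyketal through the ring peroxycarbenium ion (ketal exchange) should converge on the thermodynamic C6 epimer, with methoxy axial (anomeric effect) and both carbon chains equatorial, which with the fixed 3S centre is 6R (methoxy cis to the acetate arm); C3 is a secondary alkyl peroxide carbon and cannot ionise.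

**Step 8**
Reactants: 15 methyl 2-[(3S,6R)-6-methoxy-6-[5-(triisopropylsilyl)pent-4-yn-1-yl]-1,2-dioxan-3-yl]acetate
Product: 16 methyl 2-[(3S,6R)-6-methoxy-6-(pent-4-yn-1-yl)-1,2-dioxan-3-yl]acetate
Conditions: TBAF–AcOH (1:1, 1.5 equiv), THF, 0 °C → rt
Reagents that add atoms: none
Why: Fluoride-induced protodesilylation of the alkynylsilane, buffered with acetic acid so that no base strong enough for ester enolisation and retro-oxa-Michael opening at C3 is present.

**Step 9**
Reactants: 17 dec-9-en-1-ol
Product: 18 dec-9-enal
Conditions: IBX, EtOAc, 80 °C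
Reagents that add atoms: none
Why: IBX oxidation of a primary alcohol stops at the aldehyde and leaves the terminal alkene alone.

**Step 10**
Reactants: 18 dec-9-enal
Product: 19 (E)-1-iodoundeca-1,10-diene
Conditions: CrCl2 (6 equiv), CHI3 (2 equiv), THF–1,4-dioxane (1:6), 0 °C → rt
Reagents that add atoms: iodoform, IC(I)I
Why: Takai olefination, in which the gem-dichromium reagent from iodoform adds to the aldehyde and anti elimination gives the E-iodoalkene, the dioxane co-solvent raising the E preference, while the remote terminal alkene is inert to divalent chromium.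

**Step 11**
Reactants: 16 methyl 2-[(3S,6R)-6-methoxy-6-(pent-4-yn-1-yl)-1,2-dioxan-3-yl]acetate; 19 (E)-1-iodoundeca-1,10-diene
Product: 20 methyl 2-[(3S,6R)-6-[(6E)-hexadeca-6,15-dien-4-yn-1-yl]-6-methoxy-1,2-dioxan-3-yl]acetate
Conditions: PdCl2(PPh3)2 (5 mol %), CuI (10 mol %), Et3N, THF, rt, degassed
Reagents that add atoms: none
Why: Sonogashira coupling joins the terminal alkyne to the alkenyl iodide with retention of the E geometry at room temperature, conditions under which the dialkyl peroxyketal, the ester and both terminal alkenes are expected to persist.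

**Compound list**
1 | hex-5-ynoic acid | C#CCCCC(=O)O | starting material
2 | dilithium hex-5-ynoate acetylide | [Li+].[Li+].[C-]#CCCCC(=O)[O-] | intermediate
3 | 6-(triisopropylsilyl)hex-5-ynoic acid | CC(C)[Si](C(C)C)(C(C)C)C#CCCCC(=O)O | intermediate
4 | 1-(imidazol-1-yl)-6-(triisopropylsilyl)hex-5-yn-1-one (acyl imidazole) | CC(C)[Si](C(C)C)(C(C)C)C#CCCCC(=O)n1ccnc1 | intermediate
5 | N-methoxy-N-methyl-6-(triisopropylsilyl)hex-5-ynamide | CC(C)[Si](C(C)C)(C(C)C)C#CCCCC(=O)N(C)OC | intermediate
6 | but-3-enylmagnesium bromide | C=CCC[Mg]Br | starting material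
7 | bromomagnesium salt of the tetrahedral N-methoxy-N-methyl hemiaminal (chelate) | CC(C)[Si](C(C)C)(C(C)C)C#CCCCC(CCC=C)(O[Mg]Br)N(C)OC | intermediate
8 | 10-(triisopropylsilyl)dec-1-en-9-yn-5-one | CC(C)[Si](C(C)C)(C(C)C)C#CCCCC(=O)CCC=C | intermediate
9 | (6,6-dimethoxydec-9-en-1-yn-1-yl)triisopropylsilane | CC(C)[Si](C(C)C)(C(C)C)C#CCCCC(OC)(OC)CCC=C | intermediate
10 | hydrogen peroxide | OO | starting material
11 | (6-hydroperoxy-6-methoxydec-9-en-1-yn-1-yl)triisopropylsilane, racemic | CC(C)[Si](C(C)C)(C(C)C)C#CCCCC(OC)(OO)CCC=C | intermediate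
12 | carbon monoxide | [C-]#[O+] | starting material
13 | methanol | CO | starting material
14 | methyl 2-[(3S)-6-methoxy-6-[5-(triisopropylsilyl)pent-4-yn-1-yl]-1,2-dioxan-3-yl]acetate, C6 epimer mixture | CC(C)[Si](C(C)C)(C(C)C)C#CCCCC1(OC)CC[C@@H](CC(=O)OC)OO1 | intermediate
15 | methyl 2-[(3S,6R)-6-methoxy-6-[5-(triisopropylsilyl)pent-4-yn-1-yl]-1,2-dioxan-3-yl]acetate | CC(C)[Si](C(C)C)(C(C)C)C#CCCC[C@]1(OC)CC[C@@H](CC(=O)OC)OO1 | intermediate
16 | methyl 2-[(3S,6R)-6-methoxy-6-(pent-4-yn-1-yl)-1,2-dioxan-3-yl]acetate | C#CCCC[C@]1(OC)CC[C@@H](CC(=O)OC)OO1 | intermediate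
17 | dec-9-en-1-ol | C=CCCCCCCCCO | starting material
18 | dec-9-enal | C=CCCCCCCCC=O | intermediate
19 | (E)-1-iodoundeca-1,10-diene | C=CCCCCCCC/C=C/I | intermediate
20 | methyl 2-[(3S,6R)-6-[(6E)-hexadeca-6,15-dien-4-yn-1-yl]-6-methoxy-1,2-dioxan-3-yl]acetate | C=CCCCCCCC/C=C/C#CCCC[C@]1(OC)CC[C@@H](CC(=O)OC)OO1 | target

**Step count**
Total: 11 steps. Longest linear sequence: 9 steps (steps 1–8 and 11, from hex-5-ynoic acid).

**Steps most likely to fail**

Step 6 (proposed new method). The hydroperoxide may be lost before oxypalladation, by palladium/CO-mediated reduction of the O–O bond or by Lewis-acid ionisation of the peroxyketal. Enantiofacial control at C3 may also be poor, either because the ligand differentiates the faces of a monosubstituted alkene weakly or because the C6 centre steers the mismatched half of the racemate. The fallback uses known chemistry and sets out from ketal 9. Cross-metathesis with methyl acrylate (second-generation Hoveyda–Grubbs catalyst, CH2Cl2, 40 °C) should give methyl (E)-6,6-dimethoxy-11-(triisopropylsilyl)undec-2-en-10-ynoate F1. Exchange with H2O2 under the conditions of step 5 should give methyl (E)-6-hydroperoxy-6-methoxy-11-(triisopropylsilyl)undec-2-en-10-ynoate F2. Et2NH in CF3CH2OH at rt should then bring about the intramolecular 6-exo conjugate addition of the hydroperoxide to the enoate, giving the dioxane ester racemic at C3 and mixed at C6, F3. Equilibration as in step 7 should give the racemic cis compound, rac-(3S,6R) dioxane ester F4. Preparative HPLC on a chiral stationary phase then separates the enantiomers, and the route is rejoined at 15. Enantiocontrol in this fallback comes from resolution, not from a catalyst.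

Step 5. Exchange may run on to the gem-dihydroperoxide, or adventitious water may hydrolyse the ketal back to ketone 8. The fallback replaces exchange by addition and sets out from ketal 9. Elimination of methanol with TMSOTf and i-Pr2NEt (CH2Cl2, −20 °C → rt) should give the methyl enol ethers, triisopropyl(6-methoxydeca-5,9-dien-1-yn-1-yl)silane F5 and its regioisomer triisopropyl(6-methoxydeca-6,9-dien-1-yn-1-yl)silane F6, each as an E/Z mixture. Markovnikov addition of anhydrous H2O2 in Et2O with catalytic pyridinium p-toluenesulfonate at 0 °C converts both regioisomers into the same hydroperoxyketal, and the route is rejoined at 11.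

Step 11. Monovalent copper with amine, or zerovalent palladium, may cleave the O–O bond reductively; oxidative homocoupling of alkyne 16 and amine-induced β-elimination at C3 are further losses. The fallback avoids copper and amine and sets out from 16 and 18. Alkyne 16 with N-bromosuccinimide and catalytic AgNO3 in acetone should give methyl 2-[(3S,6R)-6-(5-bromopent-4-yn-1-yl)-6-methoxy-1,2-dioxan-3-yl]acetate F7. Aldehyde 18 with Cl2CHBpin, CrCl2 and LiI in THF (boron variant of the Takai olefination) should give (E)-4,4,5,5-tetramethyl-2-(undeca-1,10-dien-1-yl)-1,3,2-dioxaborolane F8. Suzuki–Miyaura coupling of the 1-bromoalkyne with the alkenylboronate (Pd(PPh3)4, K3PO4, THF–H2O, rt) then joins the route at 20.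

**Further compounds**
F1 | step 6 | methyl (E)-6,6-dimethoxy-11-(triisopropylsilyl)undec-2-en-10-ynoate | CC(C)[Si](C(C)C)(C(C)C)C#CCCCC(OC)(OC)CC/C=C/C(=O)OC
F2 | step 6 | methyl (E)-6-hydroperoxy-6-methoxy-11-(triisopropylsilyl)undec-2-en-10-ynoate, racemic | CC(C)[Si](C(C)C)(C(C)C)C#CCCCC(OC)(OO)CC/C=C/C(=O)OC
F3 | step 6 | methyl 2-[6-methoxy-6-[5-(triisopropylsilyl)pent-4-yn-1-yl]-1,2-dioxan-3-yl]acetate, racemic at C3 and mixed at C6 | CC(C)[Si](C(C)C)(C(C)C)C#CCCCC1(OC)CCC(CC(=O)OC)OO1
F4 | step 6 | rac-(3S,6R) methyl 2-[6-methoxy-6-[5-(triisopropylsilyl)pent-4-yn-1-yl]-1,2-dioxan-3-yl]acetate, racemate with relative configuration shown | CC(C)[Si](C(C)C)(C(C)C)C#CCCC[C@]1(OC)CC[C@@H](CC(=O)OC)OO1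
F5 | step 5 | triisopropyl(6-methoxydeca-5,9-dien-1-yn-1-yl)silane, E/Z mixture | CC(C)[Si](C(C)C)(C(C)C)C#CCCC=C(OC)CCC=C
F6 | step 5 | triisopropyl(6-methoxydeca-6,9-dien-1-yn-1-yl)silane, E/Z mixture | CC(C)[Si](C(C)C)(C(C)C)C#CCCCC(OC)=CCC=C
F7 | step 11 | methyl 2-[(3S,6R)-6-(5-bromopent-4-yn-1-yl)-6-methoxy-1,2-dioxan-3-yl]acetate | BrC#CCCC[C@]1(OC)CC[C@@H](CC(=O)OC)OO1
F8 | step 11 | (E)-4,4,5,5-tetramethyl-2-(undeca-1,10-dien-1-yl)-1,3,2-dioxaborolane | C=CCCCCCCC/C=C/B1OC(C)(C)C(C)(C)O1
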